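**Retrosynthetic overview**
1. C9–C11 bond last: Negishi acylation of the acid chloride of lactone acid 12 with 2-(furan-3-yl)ethylzinc iodide, so the furan only meets mild, neutral conditions.
2. 12 comes from hydroxy lactone 10 (acetylation, then hydrogenolysis). The γ-lactone (second ring) closes from the anti-diol of an L-proline aldol of aldehyde 7 with hydroxyacetone; the aldol sets C6/C7 and the lactonisation fixes the ring CH.
3. 7 comes from the C2-symmetric ketone 5 by a one-carbon homologation (spiro-epoxide, then Meinwald 1,2-shift); symmetry makes the face and stereochemistry at the central carbon irrelevant.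
4. 5 (the cyclohexane, first ring, both quaternary centres) comes from cyclobutanone by two consecutive enantioselective ring expansions (4→5→6) with benzyl 2-diazopropanoate.

Assumption: the benzyl ester of the alanine starting material is counted as a protecting group (alanine itself has six heavy atoms), and 2-(furan-3-yl)ethanol is taken as commercial.

**Step 1**
Reactants: 1 L-alanine benzyl ester hydrochloride
Product: 2 benzyl 2-diazopropanoate
Conditions: NaNO2, NaOAc, cat. H2SO4, H2O/CH2Cl2, 0 °C
Reagents that add atoms: sodium nitrite, [Na+].[O-]N=O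
Why: Diazotisation of an α-amino ester; the diazonium ion loses its acidic α-proton to give the ester-stabilised diazo compound (the alanine stereocentre is deliberately erased).

**Step 2**
Reactants: 3 cyclobutanone; 2 benzyl 2-diazopropanoate (2.3 equiv, slow addition)
Product: 5 dibenzyl (1S,3S)-1,3-dimethyl-2-oxocyclohexane-1,3-dicarboxylate, via cyclopentanone keto ester 4 (not isolated)
Conditions: Sc(OTf)3 (10 mol%), chiral N,N′-dioxide ligand (12 mol%, antipode giving the S,S series), 4 Å MS, CH2Cl2, −20 °C (first insertion) then 30 °C (second insertion)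
Reagents that add atoms: none
Why: Proposed new method: the Sc(III)-activated ketone is attacked by the diazo carbon and loss of N2 from the diazonium betaine drives a 1,2-shift of a ring CH2 (4→5 ring), after which the α-quaternary β-keto ester 4, held on Sc as a chelate, repeats the sequence on its only migratable flank (the ester-bearing quaternary carbon is a poor migrating group) to give the cyclohexanone, the same catalyst face selection setting both quaternary centres as S,S (a meso isomer would be a separable diastereomer, and a third insertion is blocked by the 2,2,6,6-substitution); the closest known reaction is the single catalytic enantioselective Tiffeneau–Demjanov-type homologation of cyclic ketones with α-alkyl-α-diazo esters, not yet shown twice in one pot or on an α-quaternary β-keto ester.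

**Step 3**
Reactants: 5 dibenzyl (1S,3S)-1,3-dimethyl-2-oxocyclohexane-1,3-dicarboxylate
Product: 6 dibenzyl (4S,8S)-4,8-dimethyl-1-oxaspiro[2.5]octane-4,8-dicarboxylate
Conditions: Me3S+ I−, KHMDS, THF, −10 °C to rt
Reagents that add atoms: trimethylsulfonium iodide, C[S+](C)C.[I-]
Why: Corey–Chaykovsky epoxidation; the small ylide adds to the non-enolisable, ester-activated ketone, and because the two faces are homotopic (C2 axis) only one epoxide can form.

**Step 4**
Reactants: 6 dibenzyl (4S,8S)-4,8-dimethyl-1-oxaspiro[2.5]octane-4,8-dicarboxylate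
Product: 7 dibenzyl (1S,3S)-2-formyl-1,3-dimethylcyclohexane-1,3-dicarboxylate
Conditions: BF3·OEt2 (20 mol%), CH2Cl2, −40 to 0 °C
Reagents that add atoms: none
Why: Meinwald rearrangement; Lewis-acid opening at the tertiary epoxide carbon with a 1,2-hydride shift gives the aldehyde, whose new CH carbon is non-stereogenic in the C2-symmetric diester.

**Step 5**
Reactants: 7 dibenzyl (1S,3S)-2-formyl-1,3-dimethylcyclohexane-1,3-dicarboxylate; 8 hydroxyacetone (excess)
Product: 10 benzyl (3S,3aR,4S,7aS)-3-[(1S)-1-hydroxy-2-oxopropyl]-4,7a-dimethyl-1-oxooctahydro-2-benzofuran-4-carboxylate, via anti-aldol diol 9 (not isolated)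
Conditions: L-proline (30 mol%), hydroxyacetone/DMSO 1:4, rt, 72 h; then CSA (10 mol%), PhMe, 50 °C
Reagents that add atoms: none
Why: Proline-catalysed direct aldol of hydroxyacetone (enamine at the hydroxylated carbon, Houk–List transition state) gives the anti-(S,S)-diol under catalyst control, and acid-catalysed γ-lactonisation of the new secondary OH onto the cis ester (cis-fused five-membered ring closes fastest) differentiates the two esters and so sets the ring CH centre.

**Step 6**
Reactants: 10 benzyl (3S,3aR,4S,7aS)-3-[(1S)-1-hydroxy-2-oxopropyl]-4,7a-dimethyl-1-oxooctahydro-2-benzofuran-4-carboxylate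
Product: 11 benzyl (3S,3aR,4S,7aS)-3-[(1S)-1-acetoxy-2-oxopropyl]-4,7a-dimethyl-1-oxooctahydro-2-benzofuran-4-carboxylate
Conditions: Ac2O, pyridine, cat. DMAP, CH2Cl2, 0 °C
Reagents that add atoms: acetic anhydride, CC(=O)OC(C)=O
Why: Standard O-acetylation of the only free hydroxyl; mild, cold conditions avoid epimerising the α-acyloxy ketone centre.

**Step 7**
Reactants: 11 benzyl (3S,3aR,4S,7aS)-3-[(1S)-1-acetoxy-2-oxopropyl]-4,7a-dimethyl-1-oxooctahydro-2-benzofuran-4-carboxylate
Product: 12 (3S,3aR,4S,7aS)-3-[(1S)-1-acetoxy-2-oxopropyl]-4,7a-dimethyl-1-oxooctahydro-2-benzofuran-4-carboxylic acid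
Conditions: H2 (1 atm), 10% Pd/C, EtOAc, rt
Reagents that add atoms: none
Why: Benzyl ester hydrogenolysis under neutral conditions leaves the lactone, acetate and ketone untouched (no furan is present yet).

**Step 8**
Reactants: 13 2-(furan-3-yl)ethanol
Product: 14 3-(2-iodoethyl)furan
Conditions: I2, PPh3, imidazole, CH2Cl2, 0 °C to rt
Reagents that add atoms: iodine, II
Why: Appel-type (Garegg–Samuelsson) iodination of a primary alcohol via the alkoxyphosphonium ion and SN2 displacement by iodide.

**Step 9**
Reactants: 12 (3S,3aR,4S,7aS)-3-[(1S)-1-acetoxy-2-oxopropyl]-4,7a-dimethyl-1-oxooctahydro-2-benzofuran-4-carboxylic acid; 14 3-(2-iodoethyl)furan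
Product: 17 (3S,3aR,4S,7aS)-3-[(1S)-1-acetoxy-2-oxopropyl]-4-[3-(furan-3-yl)propanoyl]-4,7a-dimethylhexahydro-2-benzofuran-1(3H)-one (target), via acid chloride 15 (not isolated), via alkylzinc iodide 16 (not isolated)
Conditions: (a) 12, 1-chloro-N,N,2-trimethylprop-1-en-1-amine, CH2Cl2, 0 °C to rt; (b) 14, Zn dust, LiCl, THF, 40 °C; (c) combine, Pd(PPh3)4 (5 mol%), THF, 0 °C to rt
Reagents that add atoms: none
Why: Negishi acylation; the neutral Ghosez reagent makes the hindered acid chloride and the alkylzinc couples at the acyl–Pd stage without touching ketone, acetate, lactone or furan; no stereocentre is involved.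

**Compound list**
1 | L-alanine benzyl ester hydrochloride | C[C@H]([NH3+])C(=O)OCc1ccccc1.[Cl-] | starting material
2 | benzyl 2-diazopropanoate | CC(=[N+]=[N-])C(=O)OCc1ccccc1 | intermediate
3 | cyclobutanone | O=C1CCC1 | starting material
4 | benzyl (1S)-1-methyl-2-oxocyclopentane-1-carboxylate | C[C@]1(C(=O)OCc2ccccc2)CCCC1=O | intermediate
5 | dibenzyl (1S,3S)-1,3-dimethyl-2-oxocyclohexane-1,3-dicarboxylate | C[C@]1(C(=O)OCc2ccccc2)CCC[C@](C)(C(=O)OCc2ccccc2)C1=O | intermediate
6 | dibenzyl (4S,8S)-4,8-dimethyl-1-oxaspiro[2.5]octane-4,8-dicarboxylate | C[C@]1(C(=O)OCc2ccccc2)CCC[C@](C)(C(=O)OCc2ccccc2)C13CO3 | intermediate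
7 | dibenzyl (1S,3S)-2-formyl-1,3-dimethylcyclohexane-1,3-dicarboxylate | C[C@]1(C(=O)OCc2ccccc2)CCC[C@](C)(C(=O)OCc2ccccc2)C1C=O | intermediate
8 | hydroxyacetone | CC(=O)CO | starting material
9 | dibenzyl (1S,3S)-2-[(1S,2S)-1,2-dihydroxy-3-oxobutyl]-1,3-dimethylcyclohexane-1,3-dicarboxylate | C[C@]1(C(=O)OCc2ccccc2)CCC[C@](C)(C(=O)OCc2ccccc2)C1[C@H](O)[C@H](O)C(C)=O | intermediate
10 | benzyl (3S,3aR,4S,7aS)-3-[(1S)-1-hydroxy-2-oxopropyl]-4,7a-dimethyl-1-oxooctahydro-2-benzofuran-4-carboxylate | O[C@H](C(C)=O)[C@H]1OC(=O)[C@@]2(C)CCC[C@](C)(C(=O)OCc3ccccc3)[C@@H]12 | intermediate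
11 | benzyl (3S,3aR,4S,7aS)-3-[(1S)-1-acetoxy-2-oxopropyl]-4,7a-dimethyl-1-oxooctahydro-2-benzofuran-4-carboxylate | CC(=O)O[C@H](C(C)=O)[C@H]1OC(=O)[C@@]2(C)CCC[C@](C)(C(=O)OCc3ccccc3)[C@@H]12 | intermediate
12 | (3S,3aR,4S,7aS)-3-[(1S)-1-acetoxy-2-oxopropyl]-4,7a-dimethyl-1-oxooctahydro-2-benzofuran-4-carboxylic acid | CC(=O)O[C@H](C(C)=O)[C@H]1OC(=O)[C@@]2(C)CCC[C@](C)(C(=O)O)[C@@H]12 | intermediate
13 | 2-(furan-3-yl)ethanol | OCCc1ccoc1 | starting material
14 | 3-(2-iodoethyl)furan | ICCc1ccoc1 | intermediate
15 | (3S,3aS,4S,7aS)-3-[(1S)-1-acetoxy-2-oxopropyl]-4,7a-dimethyl-1-oxooctahydro-2-benzofuran-4-carbonyl chloride | CC(=O)O[C@H](C(C)=O)[C@H]1OC(=O)[C@@]2(C)CCC[C@](C)(C(=O)Cl)[C@@H]12 | intermediate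
16 | [2-(furan-3-yl)ethyl]zinc iodide | I[Zn]CCc1ccoc1 | intermediate
17 | (3S,3aR,4S,7aS)-3-[(1S)-1-acetoxy-2-oxopropyl]-4-[3-(furan-3-yl)propanoyl]-4,7a-dimethylhexahydro-2-benzofuran-1(3H)-one (CNP0170401.2) | CC(=O)O[C@H](C(C)=O)[C@H]1OC(=O)[C@@]2(C)CCC[C@](C)(C(=O)CCc3ccoc3)[C@@H]12 | target

**Totals**
Total step count: 9. Longest linear sequence: 8 (steps 1–7 and 9; step 8 is a one-step side branch).

**Three steps most likely to fail**

Step 2 (the proposed new double ring expansion). The second insertion into the hindered α-quaternary keto ester may stall or give the meso diester. The fallback uses known chemistry and sets out from 3 and 2. Run only the precedented single enantioselective insertion (1.05 equiv of 2, same catalyst, −20 °C) and isolate 4. Homologate 4 with benzyl diazoacetate under classical BF3·OEt2 promotion (CH2 migrates) to dibenzyl (1S)-1-methyl-2-oxocyclohexane-1,3-dicarboxylate F1. C-methylate F1 under chiral phase-transfer catalysis (MeI, Cs2CO3, N-spiro quaternary ammonium bromide, toluene, −20 °C), which returns to the route at 5.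

Step 4 (Meinwald rearrangement). The cation between two ester-bearing quaternary carbons is destabilised, and a neighbouring benzyl ester may open the epoxide instead to give a hydroxy lactone. The fallback sets out from 5, so it also bypasses step 3, and replaces the epoxide route by a carbonyl olefination. Add methoxy(trimethylsilyl)methyllithium (from MeOCH2SiMe3 and s-BuLi, THF, −78 °C) to the ketone to give dibenzyl (1S,3S)-2-hydroxy-2-[methoxy(trimethylsilyl)methyl]-1,3-dimethylcyclohexane-1,3-dicarboxylate F2. Peterson elimination with KH in THF gives dibenzyl (1S,3S)-2-(methoxymethylidene)-1,3-dimethylcyclohexane-1,3-dicarboxylate F3 (no E/Z issue because of the C2 axis). Mild hydrolysis with aqueous oxalic acid in THF returns to the route at 7.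

Step 5 (aldol and lactonisation). The aldehyde sits between two quaternary carbons, so enamine addition may be too slow or the substrate may override the catalyst. The fallback sets out from 7. Horner–Wadsworth–Emmons reaction with dimethyl (2-oxopropyl)phosphonate (LiCl, DBU, MeCN) gives dibenzyl (1S,3S)-1,3-dimethyl-2-[(1E)-3-oxobut-1-en-1-yl]cyclohexane-1,3-dicarboxylate F4. Catalytic asymmetric nucleophilic epoxidation (La–BINOL–Ph3As=O, TBHP, ligand antipode chosen for the trans (2R,3S)-oxirane) gives dibenzyl (1S,3S)-2-[(2R,3S)-3-acetyloxiran-2-yl]-1,3-dimethylcyclohexane-1,3-dicarboxylate F5. Acid treatment (CSA, wet CH2Cl2) lets the cis ester carbonyl open the epoxide 5-exo at the ring-side carbon with inversion; this net anti addition gives the same hydroxy lactone and returns to the route at 10.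

**Further compounds**
F1 | step 2 | dibenzyl (1S)-1-methyl-2-oxocyclohexane-1,3-dicarboxylate (C3 epimers and enol) | C[C@]1(C(=O)OCc2ccccc2)CCCC(C(=O)OCc2ccccc2)C1=O
F2 | step 4 | dibenzyl (1S,3S)-2-hydroxy-2-[methoxy(trimethylsilyl)methyl]-1,3-dimethylcyclohexane-1,3-dicarboxylate | COC([Si](C)(C)C)C1(O)[C@@](C)(C(=O)OCc2ccccc2)CCC[C@]1(C)C(=O)OCc1ccccc1
F3 | step 4 | dibenzyl (1S,3S)-2-(methoxymethylidene)-1,3-dimethylcyclohexane-1,3-dicarboxylate | COC=C1[C@@](C)(C(=O)OCc2ccccc2)CCC[C@]1(C)C(=O)OCc1ccccc1
F4 | step 5 | dibenzyl (1S,3S)-1,3-dimethyl-2-[(1E)-3-oxobut-1-en-1-yl]cyclohexane-1,3-dicarboxylate | C[C@]1(C(=O)OCc2ccccc2)CCC[C@](C)(C(=O)OCc2ccccc2)C1/C=C/C(C)=O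
F5 | step 5 | dibenzyl (1S,3S)-2-[(2R,3S)-3-acetyloxiran-2-yl]-1,3-dimethylcyclohexane-1,3-dicarboxylate | C[C@]1(C(=O)OCc2ccccc2)CCC[C@](C)(C(=O)OCc2ccccc2)C1[C@H]3O[C@@H]3C(C)=O
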